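**Retrosynthetic overview**
1. No ring is built: both benzene rings are bought as 4-bromo-2-methoxyphenol (1). The only ring–ring bond is made first, by oxidative ortho–ortho dimerisation of 1 to the dibromobiphenol 2.
2. Key disconnection: both aryl–CH2 bonds of the target at once. Each is cut into an aryl bromide carbon of 2 and the β-carbon of a propanoate homoenolate, the zinc reagent 3; the ester β-carbon, normally an acceptor site, is used as the nucleophile.
3. The twofold coupling is run on the unprotected bis-phenol, and the diester 4 is saponified in the same pot to the target 5.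

Assumption: the target has no stereocentre and its biaryl axis carries only two ortho substituents (both OH), so it is achiral and "single enantiomer" means the compound itself.

**Step 1**
Reactants: 1 4-bromo-2-methoxyphenol (2 equiv)
Product: 2 5,5'-dibromo-3,3'-dimethoxy-[1,1'-biphenyl]-2,2'-diol
Conditions: FeCl3 (10 mol %), t-BuOOt-Bu (0.6 equiv), (CF3)2CHOH, rt, 16 h
Reagents that add atoms: none
Why: Oxidative phenol coupling (dehydrogenative homo-coupling): the FeCl3-bound phenoxyl radical of 1 has its para position blocked by bromine and one ortho position blocked by methoxy, so C–C bond formation takes place at the free ortho carbon of each ring and tautomerisation gives the 2,2'-biphenol, with no stereocentre formed.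

**Step 2**
Reactants: 2 5,5'-dibromo-3,3'-dimethoxy-[1,1'-biphenyl]-2,2'-diol; 3 (3-ethoxy-3-oxopropyl)zinc bromide (commercial 0.5 M solution in THF, 5 equiv)
Product: 5 3,3'-(6,6'-dihydroxy-5,5'-dimethoxy-[1,1'-biphenyl]-3,3'-diyl)dipropanoic acid, via diethyl ester 4 (not isolated)
Conditions: Pd(OAc)2 (4 mol %), SPhos (2-dicyclohexylphosphino-2',6'-dimethoxybiphenyl, 8 mol %), 3 added over 1 h, THF, 25 to 50 °C; then LiOH (12 equiv), MeOH/H2O, 50 °C, argon; then 1 M HCl to pH 2
Reagents that add atoms: (3-ethoxy-3-oxopropyl)zinc bromide 3, CCOC(=O)CC[Zn]Br; lithium hydroxide, [Li+].[OH-]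
Why: Twofold Negishi cross-coupling of a carbonyl-chelated zinc ester homoenolate, in which oxidative addition of each Ar–Br bond to zerovalent palladium, transmetalation and fast reductive elimination from the SPhos complex outrun both β-hydride elimination and protonation by the free phenols, followed by BAc2 saponification of the two ethyl esters in the same pot; no stereocentre is formed.

**Compound list**
1 | 4-bromo-2-methoxyphenol (4-bromoguaiacol) | COc1cc(Br)ccc1O | starting material
2 | 5,5'-dibromo-3,3'-dimethoxy-[1,1'-biphenyl]-2,2'-diol | COc1cc(Br)cc(-c2cc(Br)cc(OC)c2O)c1O | intermediate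
3 | (3-ethoxy-3-oxopropyl)zinc bromide | CCOC(=O)CC[Zn]Br | starting material
4 | diethyl 3,3'-(6,6'-dihydroxy-5,5'-dimethoxy-[1,1'-biphenyl]-3,3'-diyl)dipropanoate | CCOC(=O)CCc1cc(OC)c(O)c(-c2cc(CCC(=O)OCC)cc(OC)c2O)c1 | intermediate
5 | 3,3'-(6,6'-dihydroxy-5,5'-dimethoxy-[1,1'-biphenyl]-3,3'-diyl)dipropanoic acid | COc1cc(CCC(=O)O)cc(-c2cc(CCC(=O)O)cc(OC)c2O)c1O | target

**Step count and risks**
Total step count: 2. Longest linear sequence: 2 (1 → 2 → 5).

The route has only two steps, so the three most likely failure points are step 1 and the two stages of step 2.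

Step 1, oxidative dimerisation. The risks are C–O coupling, over-oxidation of the product biphenol, or loss of bromine through coupling at the para carbon. The fallback inverts the order of events; it sets out from 1 and comes back at 4. Compound 1 is first coupled with 3 (Pd(OAc)2, SPhos, THF, 25 to 50 °C) to give ethyl 3-(4-hydroxy-3-methoxyphenyl)propanoate F1. This is a para-alkyl guaiacol, a more electron-rich substrate that should dimerise more readily than 1. Oxidative ortho–ortho coupling of F1 (FeCl3 cat., t-BuOOt-Bu, (CF3)2CHOH, rt) then gives the diester 4, which is saponified to 5 with LiOH as in the second stage of step 2.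

Step 2, coupling stage. The free phenols may quench the zinc reagent, the electron-rich zinc biphenoxide may stall oxidative addition, or the biphenol may bind palladium. The fallback masks the phenols as esters that come off in the existing saponification; it sets out from 2 and comes back at 5. Acetylation of 2 (Ac2O, pyridine, DMAP cat., rt) gives 5,5'-dibromo-3,3'-dimethoxy-[1,1'-biphenyl]-2,2'-diyl diacetate F2. F2 has no acidic proton and a less electron-rich C–Br bond. Twofold Negishi coupling of F2 with 3 under the same catalyst gives diethyl 3,3'-(6,6'-diacetoxy-5,5'-dimethoxy-[1,1'-biphenyl]-3,3'-diyl)dipropanoate F3. LiOH in MeOH/H2O then cleaves the two aryl acetates and the two ethyl esters together, and acidification gives 5.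

Step 2, saponification stage. The risks are air oxidation of the electron-rich biphenolate in hot base and zinc hydroxide gels that trap material. The fallback avoids base altogether; it sets out from 2 and comes back at 5. tert-Butyl 3-bromopropanoate (CC(C)(C)OC(=O)CCBr) is treated with zinc dust and LiCl in THF to give (3-tert-butoxy-3-oxopropyl)zinc bromide F4. Coupling of F4 with 2 (Pd(OAc)2, SPhos, THF) gives di-tert-butyl 3,3'-(6,6'-dihydroxy-5,5'-dimethoxy-[1,1'-biphenyl]-3,3'-diyl)dipropanoate F5, which is isolated. Treatment of F5 with CF3CO2H in CH2Cl2 at 0 °C to rt removes both tert-butyl groups as 2-methylpropene and gives 5.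

**Further compounds**
F1 | step 1 | ethyl 3-(4-hydroxy-3-methoxyphenyl)propanoate | CCOC(=O)CCc1ccc(O)c(OC)c1
F2 | step 2 | 5,5'-dibromo-3,3'-dimethoxy-[1,1'-biphenyl]-2,2'-diyl diacetate | COc1cc(Br)cc(-c2cc(Br)cc(OC)c2OC(C)=O)c1OC(C)=O
F3 | step 2 | diethyl 3,3'-(6,6'-diacetoxy-5,5'-dimethoxy-[1,1'-biphenyl]-3,3'-diyl)dipropanoate | CCOC(=O)CCc1cc(OC)c(OC(C)=O)c(-c2cc(CCC(=O)OCC)cc(OC)c2OC(C)=O)c1
F4 | step 2 | (3-tert-butoxy-3-oxopropyl)zinc bromide | CC(C)(C)OC(=O)CC[Zn]Br
F5 | step 2 | di-tert-butyl 3,3'-(6,6'-dihydroxy-5,5'-dimethoxy-[1,1'-biphenyl]-3,3'-diyl)dipropanoate | CC(C)(C)OC(=O)CCc1cc(OC)c(O)c(-c2cc(CCC(=O)OC(C)(C)C)cc(OC)c2O)c1
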